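## The problem

Rhodisin 20 consists of two (−)-epigallocatechin gallate units, an upper one (rings A, C, B; unprimed atoms) and a lower one (rings D, F, E; primed atoms), each with a galloyl ester on O3/O3', joined only by the bond from C4 of ring C to C8' of ring D. Five stereocentres are present: 2'R,3'R of the lower unit are those of natural (−)-epigallocatechin 1 and can be bought, whereas 2R,3R,4R of the upper unit must be made, with the ring B aryl cis to O3 and ring D trans to O3. The C3 oxygen can steer C4, because a carbon nucleophile enters anti to it, but the C2/C3 pair needs reagent control and the remote lower unit offers no help. The junction has to be placed at C8' and not at the equally electron-rich C6'. Sixteen phenolic hydroxyls oxidise in air and base, the two secondary gallates are lost to base and nucleophiles, C2 epimerises in base once the ring B phenols are free, and the C4–C8' bond is cleaved by acid when rings A and D carry free hydroxyls. All phenols are therefore carried as benzyl ethers, the esters are put on late, and the last step must be neutral. The feature that opens the way is C4 itself: a doubly benzylic methine between C4a of ring A and C8' of ring D, trans to O3, which can be read as the benzylic carbon of a trans C3–C4 epoxide whose ionisation the trioxygenated ring D assists. Ring A, a symmetrical 3,5-dioxygenated phenoxy group on C2, then has an ortho carbon six atoms from C4, ready to close ring C.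

## Retrosynthesis

**20 ⇒ 19.** The sixteen O–benzyl bonds are cut. Hydrogenolysis is the only global deprotection that touches neither the esters nor the acid-labile C4–C8' bond, so the hexadecabenzyl ether 19 is the last intermediate. The forward step must be neutral and complete.

**19 ⇒ 17 + 18.** Both ester C–O(acyl) bonds are cut, giving diol 17 and two equivalents of acid chloride 18, which is prepared in its own step from acid 7. Carrying a gallate on the lower unit from the start would save the late acylation of O3', but the ester would have to survive KOH, hydroperoxide and an aryllithium. Installing both esters in one late acylation is safer. Diol 17 comes from silyl ether 16 by removal of the lower 3'-O-TBS group.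

**16 ⇒ 15 (key).** The C4–C4a bond is cut and ring C opens to the aryl ether trans-epoxide 15. Cutting C4–C8' instead would mean intermolecular arylation of a flavan C4 cation, with C6'/C8' regiochemistry and oligomerisation to control. Cutting at O1–C2 or C2–aryl would leave C4 unsolved. The chosen cut makes the bond, the ring and the C4 configuration in one intramolecular, stereospecific event. The precursor has no ring C and its three stereocentres lie on an open chain. The forward reaction must open the epoxide only at C4 and trap it with ring A before any hydride shift.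

**15 ⇒ 13 + 14.** The C2–O aryl ether bond is cut, giving the anti-epoxy alcohol 13 and the symmetrical phenol 14. Because 14 has two equivalent ortho carbons, ring A brings no regiochemical question. The forward step must invert C2 cleanly (Mitsunobu) without disturbing the epoxide.

**13 ⇒ 12 ⇒ 11.** The C2–H bond and then the two epoxide C–O bonds are removed, giving the E-enone 11. Chelation-controlled hydride delivery to epoxy ketone 12 sets C2 relative to C3. A catalytic asymmetric nucleophilic epoxidation sets C3 and C4 absolutely. Both steps run in non-acidic media, which the ring D epoxide needs.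

**11 ⇒ 6 + 9.** The C3=C4 double bond is cut by a Claisen–Schmidt disconnection into aldehyde 6 and methyl ketone 9. This is the convergence point. The whole lower unit enters as an aldehyde, so the future C4–C8' bond is simply the formyl–aryl bond of 6.

**6 ⇒ 4 ⇒ 3 ⇒ 2 ⇒ 1, and 9 ⇒ 7.** The formyl group is traced to bromide 4, whose C8' regiochemistry comes from bromination of the TBS ether 3. Compound 3 derives from 1 by benzylation of its five phenols (2) and silylation of the free 3-hydroxyl. The gallate-free catechin 1 is preferred to its 3-O-gallate because the ester would have to be removed again before the organometallic and basic steps. Ketone 9 comes from acid 7 and methyllithium. The forward steps are standard protecting-group and aromatic chemistry.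

## Roads not taken

**Alternative 1:** The cut is at both C2–aryl bonds, leading to the bis-dihydrocoumarin A2, in which both pyran rings are lactones, and two equivalents of the aryllithium A3. In the forward step A3 adds to both lactone carbonyls of A2 and the lactols are reduced in the same flask with Et3SiH/BF3·OEt2, to give the bis(triisopropylsilyl) ether A1.
- Merits: both B-type rings arrive late from one simple reagent, and two stereocentres are set in one operation. In late-stage convergence this road is better than the chosen one.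
- Weak points: A2 already contains C3, C4 and the C4–C8' bond, so the hardest problem is only moved into the preparation of A2. An aryl lactone can open to the keto phenoxide and take a second equivalent of A3. BF3·OEt2 threatens the interflavan bond. In the upper unit the face anti to the C3 silyl ether is the face shielded by the trans C4 substituent, so hydride delivery to C2 is not clearly biased.
- Comparison: the chosen plan is longer after the union, but it buys C2' and C3' with (−)-epigallocatechin and sets C2, C3 and C4 one at a time by reagent control or stereospecific opening.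

**Alternative 2:** The cut is at C4'–C4a' of ring F. The precursor A5 is the finished, galloylated upper unit with ring D attached at C4 as an open phloroglucinol ether whose O1' carries a 1-aryl-2,3-epoxypropyl chain. With AuCl3/AgOTf, C4a' opens the epoxide of A5 at its terminal carbon to give the dimer A4, which has a free lower 3'-hydroxyl.
- Merits: this ring closure is better precedented than step 10. It attacks an unsubstituted carbon, creates no stereocentre, and has no benzylic cation that could rearrange. In key-step risk this road is superior.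
- Weak points: A5 requires the C4–C8' bond to be made first by intermolecular arylation of a flavan C4 cation with a ring D nucleophile that has one free hydroxyl among three oxygens. The chiral epoxy alcohol must then be attached by etherification of a phenol flanked by the whole upper unit. The upper gallate and the interflavan bond must survive a strong Lewis acid.
- Comparison: the chosen plan never performs the intermolecular arylation. Its ring D comes ready-made and correctly substituted from the natural catechin. C4 and the C4–C4a bond are set together.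

**Alternative 3:** Ring D itself is cut. The siloxyalkyne A7, which is the upper flavan carrying a (triisopropylsiloxy)ethynyl group at C4, is heated with 3-benzyloxycyclobutenone A8, and the Danheiser benzannulation gives phenol A6.
- Merits: ring D is formed with O1' as the only free oxygen, which no desymmetrisation of a phloroglucinol can match. C4 is set early with a small alkynyl group.
- Weak points: the siloxyalkyne of A7 sits on a hindered benzylic carbon and must survive heating. After A6 all of ring F, ring E, C2' and C3' remain to be built, so none of the lower unit is bought.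
- Comparison: in ring D regiocontrol this road is the better one. The chosen plan sets against it C8'-selective bromination of a catechin derivative and a far shorter path, since the lower unit is used whole.

Key step: step 10

## Assumptions and abbreviations

Assumption: (−)-epigallocatechin 1 is bought as the single (2R,3R) enantiomer, and acid 7 and phenol 14 are bought as such (catalogue benzyl ethers of gallic acid and phloroglucinol). The sense of induction of poly-L-leucine on 11 is taken to be the one established for chalcones, (2R,3S)-epoxy ketone.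

Bn = benzyl; TBS = tert-butyldimethylsilyl; Ar = 3,4,5-tris(benzyloxy)phenyl; LU = (2R,3R)-5,7-bis(benzyloxy)-3-[(tert-butyldimethylsilyl)oxy]-2-Ar-chroman-8-yl (the lower unit bound through C8'). In open-chain intermediates the three carbons are called C2, C3 and C4 after the flavan positions they become.

## Route

Step 1
Reactants: 1 (−)-epigallocatechin, (2R,3R)-2-(3,4,5-trihydroxyphenyl)chroman-3,5,7-triol
Product: 2 penta-O-benzyl-(−)-epigallocatechin, (2R,3R)-5,7-bis(benzyloxy)-2-Ar-chroman-3-ol
Conditions: BnBr (5.5 equiv), K2CO3, DMF, 0 °C to rt, argon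
Reagents that add atoms: benzyl bromide, BrCc1ccccc1
Why: Williamson etherification of the five phenols; the weak base deprotonates only the phenols, so the secondary 3-hydroxyl stays free, and exclusion of air with fast alkylation should protect the base-sensitive C2 centre.

Step 2
Reactants: 2 penta-O-benzyl-(−)-epigallocatechin
Product: 3 tert-butyl{[(2R,3R)-5,7-bis(benzyloxy)-2-Ar-chroman-3-yl]oxy}dimethylsilane (3-O-TBS ether of 2)
Conditions: TBSCl, imidazole, DMF, rt
Reagents that add atoms: tert-butyldimethylsilyl chloride, CC(C)(C)[Si](C)(C)Cl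
Why: Standard silylation of the single secondary alcohol; the TBS ether tolerates the aryllithium, KOH, hydroperoxide, hydride and Mitsunobu steps ahead and is removed by fluoride.

Step 3
Reactants: 3 3-O-TBS ether
Product: 4 (2R,3R)-5,7-bis(benzyloxy)-8-bromo-3-[(tert-butyldimethylsilyl)oxy]-2-Ar-chroman
Conditions: NBS (1.0 equiv), CH2Cl2, −78 to 0 °C
Reagents that add atoms: N-bromosuccinimide, O=C1CCC(=O)N1Br
Why: Electrophilic aromatic bromination of the phloroglucinol-type ring, the most activated ring of 3; C8 is favoured over C6, which lies between two benzyloxy groups, as is usual for 5,7-di-O-benzyl flavan-3-ol derivatives.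

Step 4
Reactants: 4 8-bromo flavan
Product: 6 (2R,3R)-5,7-bis(benzyloxy)-3-[(tert-butyldimethylsilyl)oxy]-2-Ar-chroman-8-carbaldehyde, via 8-lithio flavan 5 (not isolated)
Conditions: n-BuLi, THF, −78 °C; DMF, −78 to 0 °C; H2O
Reagents that add atoms: N,N-dimethylformamide, CN(C)C=O
Why: Bromine–lithium exchange is faster than benzylic deprotonation at −78 °C, and formylation of the aryllithium with DMF fixes the future interflavan carbon at C8'.

Step 5
Reactants: 7 3,4,5-tris(benzyloxy)benzoic acid
Product: 9 1-[3,4,5-tris(benzyloxy)phenyl]ethan-1-one, via dilithium 1,1-diolate 8 (not isolated)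
Conditions: MeLi (2.2 equiv), THF, 0 °C to rt; aq. HCl
Reagents that add atoms: methyllithium, [Li]C
Why: Addition of methyllithium to the lithium carboxylate stops at the dilithium gem-diolate, which gives the methyl ketone only on protonation, so over-addition is avoided.

Step 6
Reactants: 6 lower-unit 8-carbaldehyde; 9 1-[3,4,5-tris(benzyloxy)phenyl]ethan-1-one
Product: 11 (E)-3-(LU)-1-Ar-prop-2-en-1-one (the chalcone), via aldol adduct 10 (not isolated)
Conditions: KOH, EtOH/THF, rt
Reagents that add atoms: none
Why: Claisen–Schmidt condensation of a non-enolisable aldehyde with a methyl ketone; E1cB dehydration of the aldol should give the thermodynamically favoured E-enone, and the alkyl TBS ether and benzyl ethers are stable to ethanolic KOH at room temperature.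

Step 7
Reactants: 11 chalcone
Product: 12 [(2R,3S)-3-(LU)oxiran-2-yl](Ar)methanone (trans-epoxy ketone)
Conditions: poly-L-leucine, urea–H2O2, DBU, THF, rt
Reagents that add atoms: hydrogen peroxide (as its urea adduct), OO
Why: Juliá–Colonna epoxidation, a Weitz–Scheffer conjugate addition of hydroperoxide held by the helical peptide; poly-L-leucine should give the (2R,3S)-epoxy ketone, setting C3 (R) and C4 (S), and the E-enone gives the trans epoxide. The purely basic medium suits an epoxide that is benzylic to ring D.

Step 8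
Reactants: 12 trans-epoxy ketone
Product: 13 (S)-[(2S,3S)-3-(LU)oxiran-2-yl](Ar)methanol (anti-epoxy alcohol)
Conditions: Zn(BH4)2, Et2O, −20 °C; then aq. NaH2PO4/Na2HPO4 buffer (pH 7)
Reagents that add atoms: none
Why: Chelation-controlled reduction: zinc bridges the carbonyl and oxirane oxygens and hydride enters from the face away from C4, which should give the anti (erythro) alcohol with C2 = S. The oxirane descriptors change from 12 only because the priorities change.

Step 9
Reactants: 13 anti-epoxy alcohol; 14 3,5-bis(benzyloxy)phenol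
Product: 15 (2R,3S)-2-{(R)-[3,5-bis(benzyloxy)phenoxy](Ar)methyl}-3-(LU)oxirane (aryl ether trans-epoxide)
Conditions: PPh3, DIAD, toluene, 0 °C to rt; chromatography on Et3N-deactivated silica
Reagents that add atoms: none
Why: Mitsunobu etherification with SN2 inversion at C2 (S to R) under neutral conditions, which places the ring A oxygen syn to the oxirane oxygen as the 2,3-cis product requires; the neighbouring oxirane carbon disfavours ionisation at C2.

Step 10
Reactants: 15 aryl ether trans-epoxide
Product: 16 (2R,3R,4R)-5,7-bis(benzyloxy)-4-(LU)-2-Ar-chroman-3-ol (perbenzylated dimer, free upper 3-OH, lower 3'-O-TBS)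
Conditions: Sc(OTf)3 (10 mol %), 4 Å molecular sieves, CH2Cl2, −78 to −20 °C; then Et3N
Reagents that add atoms: none
Why: Sc(OTf)3 binds the oxirane oxygen and the C4–O bond lengthens because C4 is benzylic to the 2,4,6-trioxygenated ring D; the ortho carbon of the 3,5-bis(benzyloxy)phenoxy group on C2 attacks C4 from the side opposite the departing oxygen, and proton loss restores ring A and frees the catalyst. The closest known reaction is the intramolecular Friedel–Crafts epoxy–arene cyclisation of trans-3-aryl glycidyl aryl ethers to trans-4-arylchroman-3-ols. Ring C closes in the 6-endo mode at the epoxide; the 5-exo mode would need attack at the non-benzylic C3. C4 is the only new stereocentre: inversion at the (S)-configured carbon of the trans-epoxide gives 4R, trans to the C3 hydroxyl, while C2 and C3 keep their C–O bonds and configurations. Regioselectivity for C4 is secured by ring D. Arene capture ahead of a 1,2-hydride shift is favoured by the phloroglucinol-type nucleophilicity of ring A, the six-membered transition state, the low temperature and the catalytic amount of Lewis acid. The two ortho carbons of ring A are equivalent, so only one chroman can form. If ionisation runs ahead of bond formation, the open cation should still be attacked anti to the scandium-bound C3 oxygen and give the same 3,4-trans product; the TBS and benzyl ethers tolerate the anhydrous catalyst.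

Step 11
Reactants: 16 perbenzylated dimer (3'-O-TBS)
Product: 17 (2R,3R,4R)-5,7-bis(benzyloxy)-4-[(2R,3R)-5,7-bis(benzyloxy)-3-hydroxy-2-Ar-chroman-8-yl]-2-Ar-chroman-3-ol (diol)
Conditions: TBAF, THF, 0 °C to rt
Reagents that add atoms: none
Why: Fluoride-induced cleavage of the secondary silyl ether; nothing else in 16 responds to fluoride.

Step 12
Reactants: 7 3,4,5-tris(benzyloxy)benzoic acid
Product: 18 3,4,5-tris(benzyloxy)benzoyl chloride
Conditions: (COCl)2, cat. DMF, CH2Cl2, 0 °C to rt; evaporation, used crude
Reagents that add atoms: oxalyl chloride, ClC(=O)C(=O)Cl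
Why: Acid chloride formation through the Vilsmeier-type chloroiminium species generated from DMF and oxalyl chloride; the by-products are gases, and the benzyl ethers are not affected at room temperature.

Step 13
Reactants: 17 diol; 18 3,4,5-tris(benzyloxy)benzoyl chloride (3 equiv in all)
Product: 19 hexadeca-O-benzylrhodisin (the 3,3'-bis[3,4,5-tris(benzyloxy)benzoate] of 17)
Conditions: DMAP, pyridine, CH2Cl2, rt to 40 °C
Reagents that add atoms: 3,4,5-tris(benzyloxy)benzoyl chloride (the second equivalent of 18 that ends up in the product), O=C(Cl)c1cc(OCc2ccccc2)c(OCc2ccccc2)c(OCc2ccccc2)c1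
Why: DMAP-catalysed acylation of both secondary alcohols through the N-acylpyridinium ion, as is usual for hindered flavan 3-hydroxyls; the C–O bonds of C3 and C3' are not broken, so configuration is retained.

Step 14
Reactants: 19 hexadeca-O-benzylrhodisin
Product: 20 rhodisin
Conditions: H2 (1 atm), Pd(OH)2 on carbon, THF/MeOH/H2O, rt; filtration under argon
Reagents that add atoms: none
Why: Hydrogenolysis of the sixteen benzyl ethers under neutral conditions, which should spare the two esters, the interflavan bond and all five stereocentres.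

## Compound list

1 | (−)-epigallocatechin, (2R,3R)-2-(3,4,5-trihydroxyphenyl)chroman-3,5,7-triol | O[C@@H]1Cc2c(O)cc(O)cc2O[C@@H]1c1cc(O)c(O)c(O)c1 | starting material
2 | penta-O-benzyl-(−)-epigallocatechin, (2R,3R)-5,7-bis(benzyloxy)-2-[3,4,5-tris(benzyloxy)phenyl]chroman-3-ol | O[C@@H]1Cc2c(OCc4ccccc4)cc(OCc4ccccc4)cc2O[C@@H]1c1cc(OCc4ccccc4)c(OCc4ccccc4)c(OCc4ccccc4)c1 | intermediate
3 | 3-O-TBS ether of 2, (2R,3R) | CC(C)(C)[Si](C)(C)O[C@@H]1Cc2c(OCc4ccccc4)cc(OCc4ccccc4)cc2O[C@@H]1c1cc(OCc4ccccc4)c(OCc4ccccc4)c(OCc4ccccc4)c1 | intermediate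
4 | 8-bromo derivative of 3, (2R,3R) | Brc2c(OCc4ccccc4)cc(OCc4ccccc4)c3c2O[C@H](c2cc(OCc4ccccc4)c(OCc4ccccc4)c(OCc4ccccc4)c2)[C@H](O[Si](C)(C)C(C)(C)C)C3 | intermediate
5 | 8-lithio derivative of 3, (2R,3R) | [Li]c2c(OCc4ccccc4)cc(OCc4ccccc4)c3c2O[C@H](c2cc(OCc4ccccc4)c(OCc4ccccc4)c(OCc4ccccc4)c2)[C@H](O[Si](C)(C)C(C)(C)C)C3 | intermediate (not isolated)
6 | (2R,3R)-5,7-bis(benzyloxy)-3-[(tert-butyldimethylsilyl)oxy]-2-[3,4,5-tris(benzyloxy)phenyl]chroman-8-carbaldehyde | O=Cc2c(OCc4ccccc4)cc(OCc4ccccc4)c3c2O[C@H](c2cc(OCc4ccccc4)c(OCc4ccccc4)c(OCc4ccccc4)c2)[C@H](O[Si](C)(C)C(C)(C)C)C3 | intermediate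
7 | 3,4,5-tris(benzyloxy)benzoic acid | OC(=O)c1cc(OCc2ccccc2)c(OCc2ccccc2)c(OCc2ccccc2)c1 | starting material
8 | dilithium 1-[3,4,5-tris(benzyloxy)phenyl]ethane-1,1-diolate | [Li]OC(C)(O[Li])c1cc(OCc2ccccc2)c(OCc2ccccc2)c(OCc2ccccc2)c1 | intermediate (not isolated)
9 | 1-[3,4,5-tris(benzyloxy)phenyl]ethan-1-one | CC(=O)c1cc(OCc2ccccc2)c(OCc2ccccc2)c(OCc2ccccc2)c1 | intermediate
10 | aldol adduct, 3-hydroxy-3-(LU)-1-Ar-propan-1-one (both carbinol epimers) | O=C(CC(O)c2c(OCc4ccccc4)cc(OCc4ccccc4)c3c2O[C@H](c2cc(OCc4ccccc4)c(OCc4ccccc4)c(OCc4ccccc4)c2)[C@H](O[Si](C)(C)C(C)(C)C)C3)c2cc(OCc4ccccc4)c(OCc4ccccc4)c(OCc4ccccc4)c2 | intermediate (not isolated)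
11 | chalcone, (E)-3-(LU)-1-Ar-prop-2-en-1-one | O=C(/C=C/c2c(OCc4ccccc4)cc(OCc4ccccc4)c3c2O[C@H](c2cc(OCc4ccccc4)c(OCc4ccccc4)c(OCc4ccccc4)c2)[C@H](O[Si](C)(C)C(C)(C)C)C3)c2cc(OCc4ccccc4)c(OCc4ccccc4)c(OCc4ccccc4)c2 | intermediate
12 | trans-epoxy ketone, [(2R,3S)-3-(LU)oxiran-2-yl](Ar)methanone | O=C([C@@H]5O[C@H]5c2c(OCc4ccccc4)cc(OCc4ccccc4)c3c2O[C@H](c2cc(OCc4ccccc4)c(OCc4ccccc4)c(OCc4ccccc4)c2)[C@H](O[Si](C)(C)C(C)(C)C)C3)c2cc(OCc4ccccc4)c(OCc4ccccc4)c(OCc4ccccc4)c2 | intermediate
13 | anti-epoxy alcohol, (S)-[(2S,3S)-3-(LU)oxiran-2-yl](Ar)methanol | O[C@H]([C@@H]5O[C@H]5c2c(OCc4ccccc4)cc(OCc4ccccc4)c3c2O[C@H](c2cc(OCc4ccccc4)c(OCc4ccccc4)c(OCc4ccccc4)c2)[C@H](O[Si](C)(C)C(C)(C)C)C3)c2cc(OCc4ccccc4)c(OCc4ccccc4)c(OCc4ccccc4)c2 | intermediate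
14 | 3,5-bis(benzyloxy)phenol | Oc1cc(OCc2ccccc2)cc(OCc2ccccc2)c1 | starting material
15 | aryl ether trans-epoxide, (2R,3S)-2-{(R)-[3,5-bis(benzyloxy)phenoxy](Ar)methyl}-3-(LU)oxirane | c1ccccc1COc1cc(OCc2ccccc2)cc(O[C@@H]([C@@H]5O[C@H]5c2c(OCc4ccccc4)cc(OCc4ccccc4)c3c2O[C@H](c2cc(OCc4ccccc4)c(OCc4ccccc4)c(OCc4ccccc4)c2)[C@H](O[Si](C)(C)C(C)(C)C)C3)c2cc(OCc4ccccc4)c(OCc4ccccc4)c(OCc4ccccc4)c2)c1 | intermediate
16 | (2R,3R,4R)-5,7-bis(benzyloxy)-4-(LU)-2-Ar-chroman-3-ol | O[C@@H]1[C@@H](c2c(OCc4ccccc4)cc(OCc4ccccc4)c3c2O[C@H](c2cc(OCc4ccccc4)c(OCc4ccccc4)c(OCc4ccccc4)c2)[C@H](O[Si](C)(C)C(C)(C)C)C3)c2c(OCc4ccccc4)cc(OCc4ccccc4)cc2O[C@@H]1c1cc(OCc4ccccc4)c(OCc4ccccc4)c(OCc4ccccc4)c1 | intermediate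
17 | diol, (2R,3R,4R)-5,7-bis(benzyloxy)-4-[(2R,3R)-5,7-bis(benzyloxy)-3-hydroxy-2-Ar-chroman-8-yl]-2-Ar-chroman-3-ol | O[C@@H]1[C@@H](c2c(OCc4ccccc4)cc(OCc4ccccc4)c3c2O[C@H](c2cc(OCc4ccccc4)c(OCc4ccccc4)c(OCc4ccccc4)c2)[C@H](O)C3)c2c(OCc4ccccc4)cc(OCc4ccccc4)cc2O[C@@H]1c1cc(OCc4ccccc4)c(OCc4ccccc4)c(OCc4ccccc4)c1 | intermediate
18 | 3,4,5-tris(benzyloxy)benzoyl chloride | O=C(Cl)c1cc(OCc2ccccc2)c(OCc2ccccc2)c(OCc2ccccc2)c1 | intermediate
19 | hexadeca-O-benzylrhodisin, upper (2R,3R,4R), lower (2R,3R), both 3-oxygens as 3,4,5-tris(benzyloxy)benzoates | O=C(O[C@@H]1[C@@H](c2c(OCc4ccccc4)cc(OCc4ccccc4)c3c2O[C@H](c2cc(OCc4ccccc4)c(OCc4ccccc4)c(OCc4ccccc4)c2)[C@H](OC(=O)c2cc(OCc4ccccc4)c(OCc4ccccc4)c(OCc4ccccc4)c2)C3)c2c(OCc4ccccc4)cc(OCc4ccccc4)cc2O[C@@H]1c1cc(OCc4ccccc4)c(OCc4ccccc4)c(OCc4ccccc4)c1)c1cc(OCc4ccccc4)c(OCc4ccccc4)c(OCc4ccccc4)c1 | intermediate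
20 | rhodisin, epigallocatechin gallate-(4β→8)-epigallocatechin gallate, upper (2R,3R,4R), lower (2R,3R) | O=C(O[C@@H]1[C@@H](c2c(O)cc(O)c3c2O[C@H](c2cc(O)c(O)c(O)c2)[C@H](OC(=O)c2cc(O)c(O)c(O)c2)C3)c2c(O)cc(O)cc2O[C@@H]1c1cc(O)c(O)c(O)c1)c1cc(O)c(O)c(O)c1 | target

## Step count and risks

Total: 14 steps. Longest linear sequence: 12 steps, from 1 to 20 through steps 1–4, 6–11, 13 and 14; steps 5 and 12 are one-step side branches from acid 7.

**Step 10 (key step).** The Lewis acid may open the epoxide faster than ring A can close. A 1,2-hydride shift from C3 would then give the C3 ketone, or a long-lived cation would lose the C4 configuration. Premature opening on handling is the same process without catalyst.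
Fallback, from 15 back to 16: the epoxide is opened on purpose at C4 with methanol (MeOH, cat. pyridinium p-toluenesulfonate, CH2Cl2, 0 °C) to the 4-methoxy-3-ol F1. F1 is acetylated (Ac2O, pyridine, DMAP) to the 4-methoxy-3-acetate F2. TMSOTf in CH2Cl2 at −78 °C then ionises the benzylic methyl ether. The C3 acetate captures the cation as a 1,3-dioxolan-2-ylium ion, which blocks the hydride shift and leaves only the face anti to O3 open to ring A. This should give the 3-O-acetyl chromanol F3, and K2CO3 in MeOH/THF returns it to 16.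

**Step 7.** Conjugate addition of hydroperoxide may be slow and poorly face-selective. The β-carbon of 11 carries a strongly donating, di-ortho-substituted aryl group, and the lower unit may be mismatched with the peptide.
Fallback, from 11 back to 12: the epoxidation is made electrophilic. 1,2-Reduction with i-Bu2AlH (toluene, −78 °C) gives the allylic alcohols F4 as both carbinol epimers. Shi epoxidation follows (KHSO5 as Oxone, K2CO3, MeCN/dimethoxymethane/aqueous buffer, 0 °C), using the L-sorbose-derived enantiomer of the fructose-derived ketone. The D-fructose ketone gives (R,R)-epoxides from trans-alkenes, and the (S,S) oxirane is needed here. This should give the epoxy alcohols F5 as carbinol epimers under basic conditions. Dess–Martin periodinane with NaHCO3 in CH2Cl2 converts both epimers to 12.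

**Step 9.** The oxyphosphonium intermediate may ionise with help from the para oxygen of ring B and erode the inversion at C2. The hindered carbinol may react slowly, so that the phenol opens the epoxide instead.
Fallback, from 12 back to 15: the ether is made with retention at carbon by arylating the oxygen instead of displacing it. Reagent-controlled Noyori transfer hydrogenation of 12 with RuCl[(S,S)-TsDPEN](p-cymene) and HCO2Na is used. This is the catalyst enantiomer that gives (S)-1-phenylethanol from acetophenone; here it corresponds to the (R) carbinol because the oxiranyl carbon outranks the aryl group. It should give the syn-epoxy alcohol F6, the C2 epimer of 13. Ullmann-type O-arylation of F6 with 1-iodo-3,5-bis(benzyloxy)benzene (CuI, 3,4,7,8-tetramethyl-1,10-phenanthroline, Cs2CO3, toluene, lowest workable temperature) then gives 15 without touching C2.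

**Step 14.** Hydrogenolysis of sixteen ethers may stall on partially debenzylated, strongly adsorbed intermediates. Prolonged reduction may cleave the benzylic C4–C8' or C2–O1 bonds. The free polyphenol oxidises in air during isolation.
Fallback, from 19 directly to 20: Lewis-acid dealkylation replaces catalytic reduction. BCl3 with pentamethylbenzene as cation scavenger (CH2Cl2, −78 °C) cleaves aryl benzyl ethers and spares aryl esters. No new intermediate is formed.

## Further compounds

F1 | step 10 | 4-methoxy-3-ol from anti methanolysis of 15 at C4 (C2 R, C3 and C4 as drawn) | c1ccccc1COc1cc(OCc2ccccc2)cc(O[C@@H]([C@H](O)[C@H](OC)c2c(OCc4ccccc4)cc(OCc4ccccc4)c3c2O[C@H](c2cc(OCc4ccccc4)c(OCc4ccccc4)c(OCc4ccccc4)c2)[C@H](O[Si](C)(C)C(C)(C)C)C3)c2cc(OCc4ccccc4)c(OCc4ccccc4)c(OCc4ccccc4)c2)c1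
F2 | step 10 | 3-acetate of F1 | c1ccccc1COc1cc(OCc2ccccc2)cc(O[C@@H]([C@H](OC(C)=O)[C@H](OC)c2c(OCc4ccccc4)cc(OCc4ccccc4)c3c2O[C@H](c2cc(OCc4ccccc4)c(OCc4ccccc4)c(OCc4ccccc4)c2)[C@H](O[Si](C)(C)C(C)(C)C)C3)c2cc(OCc4ccccc4)c(OCc4ccccc4)c(OCc4ccccc4)c2)c1
F3 | step 10 | 3-O-acetate of 16, (2R,3R,4R) | CC(=O)O[C@@H]1[C@@H](c2c(OCc4ccccc4)cc(OCc4ccccc4)c3c2O[C@H](c2cc(OCc4ccccc4)c(OCc4ccccc4)c(OCc4ccccc4)c2)[C@H](O[Si](C)(C)C(C)(C)C)C3)c2c(OCc4ccccc4)cc(OCc4ccccc4)cc2O[C@@H]1c1cc(OCc4ccccc4)c(OCc4ccccc4)c(OCc4ccccc4)c1
F4 | step 7 | allylic alcohols, (E)-3-(LU)-1-Ar-prop-2-en-1-ol, both carbinol epimers | OC(/C=C/c2c(OCc4ccccc4)cc(OCc4ccccc4)c3c2O[C@H](c2cc(OCc4ccccc4)c(OCc4ccccc4)c(OCc4ccccc4)c2)[C@H](O[Si](C)(C)C(C)(C)C)C3)c2cc(OCc4ccccc4)c(OCc4ccccc4)c(OCc4ccccc4)c2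
F5 | step 7 | epoxy alcohols, [(2S,3S)-3-(LU)oxiran-2-yl](Ar)methanol, both carbinol epimers | OC([C@@H]5O[C@H]5c2c(OCc4ccccc4)cc(OCc4ccccc4)c3c2O[C@H](c2cc(OCc4ccccc4)c(OCc4ccccc4)c(OCc4ccccc4)c2)[C@H](O[Si](C)(C)C(C)(C)C)C3)c2cc(OCc4ccccc4)c(OCc4ccccc4)c(OCc4ccccc4)c2
F6 | step 9 | syn-epoxy alcohol, (R)-[(2S,3S)-3-(LU)oxiran-2-yl](Ar)methanol | O[C@@H]([C@@H]5O[C@H]5c2c(OCc4ccccc4)cc(OCc4ccccc4)c3c2O[C@H](c2cc(OCc4ccccc4)c(OCc4ccccc4)c(OCc4ccccc4)c2)[C@H](O[Si](C)(C)C(C)(C)C)C3)c2cc(OCc4ccccc4)c(OCc4ccccc4)c(OCc4ccccc4)c2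
F0 | step 14 | none | none
A1 | alternative 1 | perbenzylated dimer as its 3,3'-bis(triisopropylsilyl) ether | CC(C)[Si](C(C)C)(C(C)C)O[C@@H]1[C@@H](c2c(OCc4ccccc4)cc(OCc4ccccc4)c3c2O[C@H](c2cc(OCc4ccccc4)c(OCc4ccccc4)c(OCc4ccccc4)c2)[C@H](O[Si](C(C)C)(C(C)C)C(C)C)C3)c2c(OCc4ccccc4)cc(OCc4ccccc4)cc2O[C@@H]1c1cc(OCc4ccccc4)c(OCc4ccccc4)c(OCc4ccccc4)c1
A2 | alternative 1 | bis-dihydrocoumarin (both pyran rings as 3-triisopropylsiloxy lactones, C4–C8' bond in place) | CC(C)[Si](C(C)C)(C(C)C)O[C@@H]1[C@@H](c2c(OCc4ccccc4)cc(OCc4ccccc4)c3c2OC(=O)[C@H](O[Si](C(C)C)(C(C)C)C(C)C)C3)c2c(OCc4ccccc4)cc(OCc4ccccc4)cc2OC1=O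
A3 | alternative 1 | 3,4,5-tris(benzyloxy)phenyllithium | [Li]c1cc(OCc2ccccc2)c(OCc2ccccc2)c(OCc2ccccc2)c1
A4 | alternative 2 | perbenzylated dimer with upper 3-O-gallate and free lower 3'-hydroxyl | O=C(O[C@@H]1[C@@H](c2c(OCc4ccccc4)cc(OCc4ccccc4)c3c2O[C@H](c2cc(OCc4ccccc4)c(OCc4ccccc4)c(OCc4ccccc4)c2)[C@H](O)C3)c2c(OCc4ccccc4)cc(OCc4ccccc4)cc2O[C@@H]1c1cc(OCc4ccccc4)c(OCc4ccccc4)c(OCc4ccccc4)c1)c1cc(OCc4ccccc4)c(OCc4ccccc4)c(OCc4ccccc4)c1
A5 | alternative 2 | galloylated upper unit whose ring D is an open aryl ether carrying the 1-aryl-2,3-epoxypropyl chain on O1' | O=C(O[C@@H]1[C@@H](c2c(OCc4ccccc4)cc(OCc4ccccc4)cc2O[C@H](c2cc(OCc4ccccc4)c(OCc4ccccc4)c(OCc4ccccc4)c2)[C@H]3CO3)c2c(OCc4ccccc4)cc(OCc4ccccc4)cc2O[C@@H]1c1cc(OCc4ccccc4)c(OCc4ccccc4)c(OCc4ccccc4)c1)c1cc(OCc4ccccc4)c(OCc4ccccc4)c(OCc4ccccc4)c1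
A6 | alternative 3 | upper unit bearing ring D as 2-hydroxy-4-benzyloxy-6-triisopropylsiloxyphenyl on C4 | CC(C)(C)[Si](C)(C)O[C@@H]1[C@@H](c2c(O)cc(OCc4ccccc4)cc2O[Si](C(C)C)(C(C)C)C(C)C)c2c(OCc4ccccc4)cc(OCc4ccccc4)cc2O[C@@H]1c1cc(OCc4ccccc4)c(OCc4ccccc4)c(OCc4ccccc4)c1
A7 | alternative 3 | upper unit bearing a (triisopropylsiloxy)ethynyl group on C4 | CC(C)(C)[Si](C)(C)O[C@@H]1[C@@H](C#CO[Si](C(C)C)(C(C)C)C(C)C)c2c(OCc4ccccc4)cc(OCc4ccccc4)cc2O[C@@H]1c1cc(OCc4ccccc4)c(OCc4ccccc4)c(OCc4ccccc4)c1
A8 | alternative 3 | 3-(benzyloxy)cyclobut-2-en-1-one | O=C1CC(OCc2ccccc2)=C1
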